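**Plan**
1. Retrosynthesis: the nonyl chain is taken back to a non-1-ynyl group. The C8–C(alkynyl) bond and the ring bond N9–C8 are then cut, which gives non-1-yne and an open-chain N-propioloyl triamine. The amide bond and the two N–C bonds to N,N'-dimethylbutane-1,4-diamine are cut last.
2. Enabling feature: ring carbon C8 is alpha to ring nitrogen N9 and beta to the lactam carbonyl C6. The N9–C8–C7–C6(=O) array of the 17-membered ring is therefore the retron of an amine/propiolamide conjugate addition, and the cyclic enaminone so formed is a latent iminium ion at C8.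
3. Forward: the chain is joined by N-alkylation, cyanoethylation, nitrile reduction and N-propioloylation. The 17-membered ring, the only ring, arises in the key step by conjugate addition of the terminal methylamino nitrogen, and the acetylide adds to the ring iminium ion in the same flask.
4. Stereochemistry: the single stereocenter C8 is set in the key step by the chiral CuBr/Quinap catalyst. The alkynyl intermediate is 8S and becomes 8R on saturation only through the change in CIP priority.

Key step: step 6

Assumption: 1 and 2 are taken to be catalogue chemicals; ring atoms are numbered as in 1,5,9,13-tetraazacycloheptadecan-6-one (N5 amide nitrogen, C6 carbonyl, C8 stereocenter, N9 its methylated nitrogen).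

**Step 1**
Reactants: 1 N,N'-dimethylbutane-1,4-diamine; 2 tert-butyl (3-bromopropyl)(methyl)carbamate
Product: 3 tert-butyl methyl(3-{methyl[4-(methylamino)butyl]amino}propyl)carbamate
Conditions: 1 (5 equiv), K2CO3, MeCN, 50 °C; excess 1 distilled off
Reagents that add atoms: none
Why: SN2 N-alkylation of a secondary amine by a primary bromide, in which the five-fold excess of the symmetrical diamine should hold back dialkylation.

**Step 2**
Reactants: 3 tert-butyl methyl(3-{methyl[4-(methylamino)butyl]amino}propyl)carbamate; 4 acrylonitrile
Product: 5 tert-butyl (3-{[4-{(2-cyanoethyl)(methyl)amino}butyl](methyl)amino}propyl)(methyl)carbamate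
Conditions: 4 (1.2 equiv), MeOH, rt
Reagents that add atoms: none
Why: Aza-Michael addition (cyanoethylation) of the one remaining secondary amine, which should stop cleanly at the tertiary amine.

**Step 3**
Reactants: 5 tert-butyl (3-{[4-{(2-cyanoethyl)(methyl)amino}butyl](methyl)amino}propyl)(methyl)carbamate
Product: 6 tert-butyl (3-{[4-{(3-aminopropyl)(methyl)amino}butyl](methyl)amino}propyl)(methyl)carbamate
Conditions: H2 (4 bar), Raney Ni, 7 M NH3 in MeOH, rt
Reagents that add atoms: none
Why: Heterogeneous hydrogenation of the nitrile to the primary amine, with ammonia suppressing secondary-amine formation and the Boc carbamate inert to the conditions.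

**Step 4**
Reactants: 6 tert-butyl (3-{[4-{(3-aminopropyl)(methyl)amino}butyl](methyl)amino}propyl)(methyl)carbamate; 7 propiolic acid
Product: 8 tert-butyl methyl(3-{methyl[4-(methyl{3-[(prop-2-ynoyl)amino]propyl}amino)butyl]amino}propyl)carbamate
Conditions: DCC (1.1 equiv), CH2Cl2, −10 to 0 °C
Reagents that add atoms: none
Why: Carbodiimide amide coupling at the only acylable nitrogen; at low temperature the acid rests as its unreactive ammonium propiolate until activated, so N-acylation should outrun conjugate addition to the triple bond.

**Step 5**
Reactants: 8 tert-butyl methyl(3-{methyl[4-(methyl{3-[(prop-2-ynoyl)amino]propyl}amino)butyl]amino}propyl)carbamate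
Product: 9 N-[3-(methyl{4-[methyl(3-(methylamino)propyl)amino]butyl}amino)propyl]prop-2-ynamide tris(trifluoroacetate)
Conditions: TFA/CH2Cl2 (1:3), 0 °C to rt; evaporate, triturate with Et2O
Reagents that add atoms: trifluoroacetic acid, OC(=O)C(F)(F)F
Why: Acidolysis of the Boc carbamate, with the product kept as its salt because the protonated methylamino group cannot add to the propiolamide before step 6.

**Step 6**
Reactants: 9 N-[3-(methyl{4-[methyl(3-(methylamino)propyl)amino]butyl}amino)propyl]prop-2-ynamide tris(trifluoroacetate); 10 non-1-yne
Product: 14 (8S)-1,9,13-trimethyl-8-(non-1-yn-1-yl)-1,5,9,13-tetraazacycloheptadecan-6-one, via free-base amino propiolamide 11 (not isolated), via cyclic E-enaminone 12 (not isolated), via ring iminium trifluoroacetate 13 (not isolated)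
Conditions: 9 added by syringe pump to iPr2NEt (3.3 equiv), MeCN, 50 °C (final 1 mM); evaporate; then 10 (3 equiv), CuBr (10 mol %), (R)-Quinap (11 mol %), 4 Å MS, toluene, 40 °C
Reagents that add atoms: none
Why: Proposed new method: freeing the base 11 lets its only N–H amine, the terminal methylamino group, add to the terminal carbon of the electron-poor propiolamide (amino-yne conjugate addition), which closes the 17-membered ring in the endo-dig mode under pseudo-dilution and gives the cyclic enaminone 12. CuBr/(R)-Quinap then turns 10 into a chiral acetylide of monovalent copper, the proton set free (buffered by the ammonium trifluoroacetate already present) adds to C7 of 12 to give the ring iminium ion 13, and transfer of the acetylide to C8 forms the C–C bond. The closest known reaction types are the CuBr-catalysed three-component amine–alkyne–alkyne coupling of secondary amines, propiolates and terminal alkynes, which runs through the same enaminoate/iminium sequence but is racemic and intermolecular, and the CuBr/Quinap-catalysed enantioselective alkynylation of enamines and of iminium ions in aldehyde–alkyne–amine couplings. The new stereocenter C8 is controlled by the ligand, which must distinguish the two faces of the iminium carbon (H against the CH2C(=O)N arm); (S)-14 is required, and the antipode of the ligand is used if the sense of induction should prove to be the opposite. The step needs ring closure to outrun oligomerisation and C–C bond formation at C8 only, and the substrate secures this because its two other amines are tertiary and its amide N–H is not nucleophilic, the propiolamide accepts the amine only at its terminal carbon, and the iminium ion has a single electrophilic carbon.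

**Step 7**
Reactants: 14 (8S)-1,9,13-trimethyl-8-(non-1-yn-1-yl)-1,5,9,13-tetraazacycloheptadecan-6-one
Product: 16 (8R)-1,9,13-trimethyl-8-nonyl-1,5,9,13-tetraazacycloheptadecan-6-one, via Z-alkenyl macrocycle 15 (not isolated)
Conditions: H2 (1 atm), 5% Pt/C, EtOH, rt
Reagents that add atoms: none
Why: Heterogeneous hydrogenation of the alkyne through the cis-alkene to the alkane, with Pt chosen over Pd because it should cause less double-bond migration and C–N hydrogenolysis, so the arrangement at C8 is kept.

**Compound list**
1 | N,N'-dimethylbutane-1,4-diamine | CNCCCCNC | starting material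
2 | tert-butyl (3-bromopropyl)(methyl)carbamate | CN(CCCBr)C(=O)OC(C)(C)C | starting material
3 | tert-butyl methyl(3-{methyl[4-(methylamino)butyl]amino}propyl)carbamate | CNCCCCN(C)CCCN(C)C(=O)OC(C)(C)C | intermediate
4 | acrylonitrile | C=CC#N | starting material
5 | tert-butyl (3-{[4-{(2-cyanoethyl)(methyl)amino}butyl](methyl)amino}propyl)(methyl)carbamate | N#CCCN(C)CCCCN(C)CCCN(C)C(=O)OC(C)(C)C | intermediate
6 | tert-butyl (3-{[4-{(3-aminopropyl)(methyl)amino}butyl](methyl)amino}propyl)(methyl)carbamate | NCCCN(C)CCCCN(C)CCCN(C)C(=O)OC(C)(C)C | intermediate
7 | propiolic acid (prop-2-ynoic acid) | C#CC(=O)O | starting material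
8 | tert-butyl methyl(3-{methyl[4-(methyl{3-[(prop-2-ynoyl)amino]propyl}amino)butyl]amino}propyl)carbamate | C#CC(=O)NCCCN(C)CCCCN(C)CCCN(C)C(=O)OC(C)(C)C | intermediate
9 | N-[3-(methyl{4-[methyl(3-(methylamino)propyl)amino]butyl}amino)propyl]prop-2-ynamide tris(trifluoroacetate) | C#CC(=O)NCCC[NH+](C)CCCC[NH+](C)CCC[NH2+]C.[O-]C(=O)C(F)(F)F.[O-]C(=O)C(F)(F)F.[O-]C(=O)C(F)(F)F | intermediate
10 | non-1-yne | CCCCCCCC#C | starting material
11 | N-[3-(methyl{4-[methyl(3-(methylamino)propyl)amino]butyl}amino)propyl]prop-2-ynamide (free base) | C#CC(=O)NCCCN(C)CCCCN(C)CCCNC | intermediate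
12 | (7E)-1,9,13-trimethyl-1,5,9,13-tetraazacycloheptadec-7-en-6-one | CN1/C=C/C(=O)NCCCN(C)CCCCN(C)CCC1 | intermediate
13 | 1,9,13-trimethyl-6-oxo-1,5,9,13-tetraazacycloheptadec-8-en-9-ium trifluoroacetate | C[N+]1=CCC(=O)NCCCN(C)CCCCN(C)CCC1.[O-]C(=O)C(F)(F)F | intermediate
14 | (8S)-1,9,13-trimethyl-8-(non-1-yn-1-yl)-1,5,9,13-tetraazacycloheptadecan-6-one | CCCCCCCC#C[C@@H]1CC(=O)NCCCN(C)CCCCN(C)CCCN1C | intermediate
15 | (8S)-1,9,13-trimethyl-8-[(1Z)-non-1-en-1-yl]-1,5,9,13-tetraazacycloheptadecan-6-one | CCCCCCC/C=C\[C@@H]1CC(=O)NCCCN(C)CCCCN(C)CCCN1C | intermediate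
16 | (8R)-1,9,13-trimethyl-8-nonyl-1,5,9,13-tetraazacycloheptadecan-6-one | CCCCCCCCC[C@@H]1CC(=O)NCCCN(C)CCCCN(C)CCCN1C | target

**Total steps:** 7. **Longest linear sequence:** 7 steps (1 to 16).

**Steps most likely to fail**

1. Step 6. Intermolecular amine–alkyne addition may compete with ring closure and give oligomers. Face discrimination in the acetylide transfer may also be weak, because the basic ring nitrogens compete with the ligand for copper or because too little iminium ion forms at a temperature at which the catalyst is still selective.
   Fallback (known chemistry, sets out from 5, returns at 16): acidolysis of the Boc group of 5 (TFA, CH2Cl2, then aqueous NaOH) would give 3-[methyl(4-{methyl[3-(methylamino)propyl]amino}butyl)amino]propanenitrile F1. F1, methyl propiolate and 10 would then be combined in the known CuBr-catalysed three-component amine–alkyne–alkyne coupling (toluene, heat, no chiral ligand). Conjugate addition should give the enamino ester methyl (2E)-3-[{3-[{4-[(2-cyanoethyl)(methyl)amino]butyl}(methyl)amino]propyl}(methyl)amino]prop-2-enoate F2 in the flask, and alkynylation of its iminium form should give racemic methyl 3-[{3-[{4-[(2-cyanoethyl)(methyl)amino]butyl}(methyl)amino]propyl}(methyl)amino]dodec-4-ynoate F3. Hydrogenation over Raney Ni (H2, NH3/MeOH) would saturate the triple bond and reduce the nitrile to racemic methyl 3-[{3-[{4-[(3-aminopropyl)(methyl)amino]butyl}(methyl)amino]propyl}(methyl)amino]dodecanoate F4. Lactamisation of F4 with Sb(OEt)3 in boiling toluene at high dilution, a ring closure established for amino esters of this polyamine lactam class, would give racemic 1,9,13-trimethyl-8-nonyl-1,5,9,13-tetraazacycloheptadecan-6-one F5. Preparative chromatography of F5 on a chiral stationary phase would separate 16 from its enantiomer. Ring closure is thus moved to an amide bond and stereocontrol is replaced by resolution.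

2. Step 4. Conjugate addition of the primary amine, or amine-induced polymerisation of the activated propiolic acid, may compete with N-acylation.
   Fallback (sets out from 6, returns at 8): 6 would be acylated with 3-(trimethylsilyl)prop-2-ynoic acid (EDC·HCl, CH2Cl2, 0 °C). The silyl group shields the terminal alkyne carbon, and the product should be tert-butyl methyl(3-{methyl[4-(methyl{3-[(3-(trimethylsilyl)prop-2-ynoyl)amino]propyl}amino)butyl]amino}propyl)carbamate F6. Protodesilylation of F6 with TBAF buffered by AcOH (THF, 0 °C) would then give 8.

3. Step 7. Double-bond migration toward nitrogen in the half-hydrogenated intermediate would erode the configuration at C8. Hydrogenolysis of the propargylic or allylic C–N bond and poisoning of the catalyst by the polyamine are further risks.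
   Fallback (sets out from 14, returns at 16): metal-free reduction with diimide, generated in the flask from excess 2-nitrobenzenesulfonohydrazide and Et3N in CH2Cl2 at rt. Concerted syn transfer of hydrogen should take 14 through the same Z-alkene 15 to 16 without a metal surface. This fallback makes no new compound (F0).

**Further compounds**
F1 | step 6 | 3-[methyl(4-{methyl[3-(methylamino)propyl]amino}butyl)amino]propanenitrile | CNCCCN(C)CCCCN(C)CCC#N
F2 | step 6 | methyl (2E)-3-[{3-[{4-[(2-cyanoethyl)(methyl)amino]butyl}(methyl)amino]propyl}(methyl)amino]prop-2-enoate | COC(=O)/C=C/N(C)CCCN(C)CCCCN(C)CCC#N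
F3 | step 6 | methyl 3-[{3-[{4-[(2-cyanoethyl)(methyl)amino]butyl}(methyl)amino]propyl}(methyl)amino]dodec-4-ynoate (racemic) | CCCCCCCC#CC(CC(=O)OC)N(C)CCCN(C)CCCCN(C)CCC#N
F4 | step 6 | methyl 3-[{3-[{4-[(3-aminopropyl)(methyl)amino]butyl}(methyl)amino]propyl}(methyl)amino]dodecanoate (racemic) | CCCCCCCCCC(CC(=O)OC)N(C)CCCN(C)CCCCN(C)CCCN
F5 | step 6 | 1,9,13-trimethyl-8-nonyl-1,5,9,13-tetraazacycloheptadecan-6-one (racemic) | CCCCCCCCCC1CC(=O)NCCCN(C)CCCCN(C)CCCN1C
F6 | step 4 | tert-butyl methyl(3-{methyl[4-(methyl{3-[(3-(trimethylsilyl)prop-2-ynoyl)amino]propyl}amino)butyl]amino}propyl)carbamate | C[Si](C)(C)C#CC(=O)NCCCN(C)CCCCN(C)CCCN(C)C(=O)OC(C)(C)C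
F0 | step 7 | none | none
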